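**Retrosynthetic overview**
- Target 13 comes from its 8,3'-bis(benzyl ether) 12 by hydrogenolysis; ring C (O1, C2, C3, C4, C4a, C8a) is the only ring formed in the route.
- Ring C is cut at three bonds at once: C4a–C4, C4–C3 and O1–C2. C4 (with its oxygen) becomes carbon monoxide, C2/C3 become the alkyne carbons of B-ring acetylene 9, and C4a/C8a–O1 become the iodide/phenol pair of A-ring o-iodophenol 5.
- The four contiguous ring-A oxygens (O1 on C8a, then O on C8, C7, C6) are all carried by 5. It comes from 2-hydroxy-3,4-dimethoxybenzaldehyde by benzylation, Baeyer–Villiger oxygenation (the CHO carbon becomes the O1-bearing carbon) and phenoxide-directed iodination at the future C4a.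
- Acetylene 9 comes from 3-hydroxy-4,5-dimethoxybenzaldehyde by benzylation and one-carbon homologation.

Key step: step 6

Remark: the target is a planar, achiral flavone with no stereogenic element, so "single enantiomer" calls for no stereocontrol; both benzaldehyde starting materials are taken as catalogue compounds.

**Step 1**
Reactants: 1 2-hydroxy-3,4-dimethoxybenzaldehyde
Product: 2 2-(benzyloxy)-3,4-dimethoxybenzaldehyde
Conditions: BnBr, K2CO3, DMF, 60 °C
Reagents that add atoms: benzyl bromide, BrCc1ccccc1
Why: Williamson etherification of the chelated 2-OH; the benzyl group masks the future 8-OH so that the phenol unveiled in step 2 is the only free OH on ring A.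

**Step 2**
Reactants: 2 2-(benzyloxy)-3,4-dimethoxybenzaldehyde
Product: 4 2-(benzyloxy)-3,4-dimethoxyphenol, via aryl formate 3 (not isolated)
Conditions: mCPBA, CH2Cl2, rt; then K2CO3 (cat.), MeOH, rt
Reagents that add atoms: mCPBA (3-chloroperoxybenzoic acid), OOC(=O)c1cccc(Cl)c1
Why: Baeyer–Villiger (Dakin-type) oxidation in which the aryl group, activated by ortho- and para-alkoxy donors, should migrate in preference to hydride to give the formate, which is methanolysed to the phenol; benzyl and methyl ethers are inert to the peracid.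

**Step 3**
Reactants: 4 2-(benzyloxy)-3,4-dimethoxyphenol
Product: 5 2-(benzyloxy)-6-iodo-3,4-dimethoxyphenol
Conditions: I2 (1.05 equiv), NaHCO3, THF/H2O, 0 °C
Reagents that add atoms: iodine, II
Why: Electrophilic aromatic iodination of the phenoxide, which should direct to C6, its only free ortho position (the para position carries OMe, the other ortho position OBn), while C5 is meta to the phenoxide oxygen.

**Step 4**
Reactants: 6 3-hydroxy-4,5-dimethoxybenzaldehyde
Product: 7 3-(benzyloxy)-4,5-dimethoxybenzaldehyde
Conditions: BnBr, K2CO3, DMF, rt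
Reagents that add atoms: benzyl bromide, BrCc1ccccc1
Why: Williamson etherification of the single phenol, which keeps a free ArOH out of the palladium carbonylation of step 6.

**Step 5**
Reactants: 7 3-(benzyloxy)-4,5-dimethoxybenzaldehyde
Product: 9 1-(benzyloxy)-5-ethynyl-2,3-dimethoxybenzene, via diazoalkene 8 (not isolated)
Conditions: dimethyl (1-diazo-2-oxopropyl)phosphonate, K2CO3, MeOH, rt
Reagents that add atoms: dimethyl (1-diazo-2-oxopropyl)phosphonate (Ohira–Bestmann reagent), COP(=O)(OC)C(=[N+]=[N-])C(C)=O
Why: Seyferth–Gilbert homologation in the Ohira–Bestmann variant; the diazomethylphosphonate anion formed by methanolysis should olefinate the aldehyde to the diazoalkene, which loses N2 and undergoes a 1,2-shift to the terminal alkyne under conditions that leave the ethers untouched.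

**Step 6**
Reactants: 5 2-(benzyloxy)-6-iodo-3,4-dimethoxyphenol; 9 1-(benzyloxy)-5-ethynyl-2,3-dimethoxybenzene
Product: 12 8-(benzyloxy)-2-[3-(benzyloxy)-4,5-dimethoxyphenyl]-6,7-dimethoxy-4H-chromen-4-one, via alkynone 10 (not isolated), via enaminone 11 (not isolated)
Conditions: PdCl2(PPh3)2 (5 mol%), dppp (5 mol%), thiourea (5 mol%), DBU (2 equiv), Et2NH, CO (1 atm), 40 °C
Reagents that add atoms: carbon monoxide, [C-]#[O+]
Why: Pd(0) should insert into the C–I bond of 5, the electron-rich aryl–Pd(II) should take up CO to an aroyl–Pd species, and amine-assisted transfer of the acetylide of 9 followed by reductive elimination should give alkynone 10 (carbonylative Sonogashira coupling). Et2NH should then add to the ynone to give enaminone 11, and the ortho phenol oxygen should displace the amine at the β-carbon by addition–elimination, closing ring C through the O1–C2 bond in what is formally a 6-endo-dig closure. The closest known reaction type is the Pd-catalysed carbonylative annulation of o-iodophenols with terminal arylacetylenes to flavones in a secondary amine. No stereocentre is formed. Two selectivities are needed: CO insertion must precede alkynylation (otherwise a 2-arylbenzofuran would form), which the four oxygen donors on the aryl–Pd and the CO atmosphere should secure, and 6-endo closure must beat 5-exo closure to an aurone, which the enaminone pathway opened by Et2NH should secure. Benzyl and methyl ethers are inert, and the benzyl group on the neighbouring oxygen leaves the O1 phenol as the only nucleophile next to the acyl group.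

**Step 7**
Reactants: 12 8-(benzyloxy)-2-[3-(benzyloxy)-4,5-dimethoxyphenyl]-6,7-dimethoxy-4H-chromen-4-one
Product: 13 8-hydroxy-2-(3-hydroxy-4,5-dimethoxyphenyl)-6,7-dimethoxy-4H-chromen-4-one
Conditions: H2 (1 atm), 10% Pd/C, EtOAc/MeOH, rt
Reagents that add atoms: none
Why: Pd-catalysed hydrogenolysis of the two benzyl aryl ethers should be much faster than reduction of the aryl-substituted chromone C2=C3 bond at 1 atm and room temperature, and the methyl ethers are inert, so stopping after uptake of two equivalents of H2 should give the target.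

**Compound list**
1 | 2-hydroxy-3,4-dimethoxybenzaldehyde | O=Cc1ccc(OC)c(OC)c1O | starting material
2 | 2-(benzyloxy)-3,4-dimethoxybenzaldehyde | O=Cc1ccc(OC)c(OC)c1OCc1ccccc1 | intermediate
3 | 2-(benzyloxy)-3,4-dimethoxyphenyl formate | O=COc1ccc(OC)c(OC)c1OCc1ccccc1 | intermediate (not isolated)
4 | 2-(benzyloxy)-3,4-dimethoxyphenol | Oc1ccc(OC)c(OC)c1OCc1ccccc1 | intermediate
5 | 2-(benzyloxy)-6-iodo-3,4-dimethoxyphenol | Oc1c(I)cc(OC)c(OC)c1OCc1ccccc1 | intermediate
6 | 3-hydroxy-4,5-dimethoxybenzaldehyde | O=Cc1cc(O)c(OC)c(OC)c1 | starting material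
7 | 3-(benzyloxy)-4,5-dimethoxybenzaldehyde | O=Cc1cc(OC)c(OC)c(OCc2ccccc2)c1 | intermediate
8 | 1-(benzyloxy)-5-(2-diazoethenyl)-2,3-dimethoxybenzene | [N-]=[N+]=C=Cc1cc(OC)c(OC)c(OCc2ccccc2)c1 | intermediate (not isolated)
9 | 1-(benzyloxy)-5-ethynyl-2,3-dimethoxybenzene | C#Cc1cc(OC)c(OC)c(OCc2ccccc2)c1 | intermediate
10 | 1-[3-(benzyloxy)-2-hydroxy-4,5-dimethoxyphenyl]-3-[3-(benzyloxy)-4,5-dimethoxyphenyl]prop-2-yn-1-one | COc1cc(C#CC(=O)c2cc(OC)c(OC)c(OCc3ccccc3)c2O)cc(OCc2ccccc2)c1OC | intermediate (not isolated)
11 | 1-[3-(benzyloxy)-2-hydroxy-4,5-dimethoxyphenyl]-3-[3-(benzyloxy)-4,5-dimethoxyphenyl]-3-(diethylamino)prop-2-en-1-one (alkene geometry not defined) | CCN(CC)C(=CC(=O)c1cc(OC)c(OC)c(OCc2ccccc2)c1O)c1cc(OC)c(OC)c(OCc2ccccc2)c1 | intermediate (not isolated)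
12 | 8-(benzyloxy)-2-[3-(benzyloxy)-4,5-dimethoxyphenyl]-6,7-dimethoxy-4H-chromen-4-one | COc1cc(-c2cc(=O)c3cc(OC)c(OC)c(OCc4ccccc4)c3o2)cc(OCc2ccccc2)c1OC | intermediate
13 | 8-hydroxy-2-(3-hydroxy-4,5-dimethoxyphenyl)-6,7-dimethoxy-4H-chromen-4-one (CNP0264497.0) | COc1cc(-c2cc(=O)c3cc(OC)c(OC)c(O)c3o2)cc(O)c1OC | target

**Step count and risk**
Total steps: 7. Longest linear sequence: 5 (steps 1, 2, 3, 6, 7); steps 4 and 5 form the second branch.

Steps most likely to fail:

1. Step 6. The aryl–palladium species may couple with the alkyne before it takes up CO, the aroyl–palladium may be captured by the amine, or the alkynone may close in the 5-exo mode. The fallback avoids carbonylation; it sets out from phenol 4 and alkyne 9 and comes back at 12. Magnesium-mediated ortho-formylation of 4 (MgCl2, Et3N, paraformaldehyde, MeCN, reflux) should give 3-(benzyloxy)-2-hydroxy-4,5-dimethoxybenzaldehyde F1, since the only free position ortho to the OH is C6. Addition of the lithium acetylide of 9 (n-BuLi, THF, −78 °C, acetylide in excess to allow for the phenoxide) should give racemic 1-[3-(benzyloxy)-2-hydroxy-4,5-dimethoxyphenyl]-3-[3-(benzyloxy)-4,5-dimethoxyphenyl]prop-2-yn-1-ol F2. MnO2 in CH2Cl2 should oxidise it to alkynone 10, and Et2NH in EtOH should close ring C to 12 through enaminone 11.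

2. Step 3. Iodination may occur at C5 (para to the benzyloxy group) or twice, or the very electron-rich phenoxide may be oxidised by iodine. The fallback replaces electrophilic substitution by directed ortho-metalation; it sets out from 4 and comes back at 5. Carbamoylation (Et2NCOCl, K2CO3, MeCN, reflux) should give 2-(benzyloxy)-3,4-dimethoxyphenyl diethylcarbamate F3. Lithiation at the only free position ortho to the carbamate (s-BuLi, TMEDA, THF, −78 °C) and an I2 quench should give 2-(benzyloxy)-6-iodo-3,4-dimethoxyphenyl diethylcarbamate F4. Hydrolysis (KOH, EtOH, reflux) should release 5.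

3. Step 7. Saturation of the C2=C3 bond of the chromone may compete with hydrogenolysis, or the hindered 8-O-benzyl group may be cleaved incompletely. The fallback replaces reductive cleavage by Lewis-acid debenzylation with a cation scavenger; it sets out from 12 and comes back at 13 with no new intermediate. BCl3 and pentamethylbenzene in CH2Cl2 at −78 °C, quenched cold with MeOH, should cleave both benzyl aryl ethers and leave the methyl ethers and the enone untouched.

**Further compounds**
F1 | step 6 | 3-(benzyloxy)-2-hydroxy-4,5-dimethoxybenzaldehyde | O=Cc1cc(OC)c(OC)c(OCc2ccccc2)c1O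
F2 | step 6 | 1-[3-(benzyloxy)-2-hydroxy-4,5-dimethoxyphenyl]-3-[3-(benzyloxy)-4,5-dimethoxyphenyl]prop-2-yn-1-ol (racemic) | COc1cc(C#CC(O)c2cc(OC)c(OC)c(OCc3ccccc3)c2O)cc(OCc2ccccc2)c1OC
F3 | step 3 | 2-(benzyloxy)-3,4-dimethoxyphenyl diethylcarbamate | CCN(CC)C(=O)Oc1ccc(OC)c(OC)c1OCc1ccccc1
F4 | step 3 | 2-(benzyloxy)-6-iodo-3,4-dimethoxyphenyl diethylcarbamate | CCN(CC)C(=O)Oc1c(I)cc(OC)c(OC)c1OCc1ccccc1
F0 | step 7 | none | none
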